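**Plan** (eudesmane numbering: ring A = C1–C5 + C10, ring B = C5–C10, C14 on C10, C15 on C4, C11(=C13)–C12O2Me on C7)
Retrosynthesis: the 5-hydroxy-4(15)-ene is traced to a C4=C5 alkene (ene reaction with singlet oxygen), the C3 ester to a C3 ketone, and the C8 acetate/C12 methyl ester pair to the cis-fused 12,8-lactone 19; ring B of 19 is then cut at C9–C10 and C7–C8.
Enabling feature: O8 lies 1,5 to C4 across the allyl unit C4–C5=C10, so it can arrive from a C4 O-vinyl ether by a [3,3] shift that also creates quaternary C10; C7 carries a 2-(methoxycarbonyl)allyl group, the retron of an allylboration of the C8 aldehyde formed in that shift.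
Forward: ring A first (steps 1–6), side chain by cross-metathesis (steps 7–8), ring B and the lactone in one operation with vinyl acetate (step 9), then lactone opening/acetylation, C3 reduction, angeloylation and the ene reaction (steps 10–13).
Stereochemistry: a lipase resolution sets C3 of ring A, which directs the Grignard addition at C4; C4 is relayed to C10 by the suprafacial rearrangement; C10 then controls C7/C8 (chair allylboration), C3 (Luche reduction) and C5 (α-face ene reaction).

Key step: step 9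

Remark: the lipase is assumed to follow the usual size preference for secondary alcohols and to acylate the (R)-enantiomer of 6 faster; the ester is the material carried on.

Step 1
Reactants: 1 2-(prop-2-en-1-yl)cyclohexane-1,3-dione
Product: 2 3-(2-methylpropoxy)-2-(prop-2-en-1-yl)cyclohex-2-en-1-one
Conditions: i-BuOH, p-TsOH·H2O (cat.), toluene, reflux, Dean–Stark
Reagents that add atoms: 2-methylpropan-1-ol CC(C)CO
Why: Acid-catalysed enol ether formation of the symmetric cyclic 1,3-dione (vinylogous ester), driven by azeotropic removal of water; no stereocentre is formed.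

Step 2
Reactants: 2 3-(2-methylpropoxy)-2-(prop-2-en-1-yl)cyclohex-2-en-1-one
Product: 4 3-methyl-2-(prop-2-en-1-yl)cyclohex-2-en-1-one, via lithium alkoxide adduct 3 (not isolated)
Conditions: MeLi, Et2O, −78 → 0 °C; then 2 M HCl, THF, rt
Reagents that add atoms: methyllithium [Li]C; water O
Why: Stork–Danheiser sequence: 1,2-addition of MeLi to the vinylogous ester, then acid hydrolysis and dehydration with carbonyl transposition gives the 2,3-disubstituted enone.

Step 3
Reactants: 4 3-methyl-2-(prop-2-en-1-yl)cyclohex-2-en-1-one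
Product: 6 rac-6-hydroxy-3-methyl-2-(prop-2-en-1-yl)cyclohex-2-en-1-one, via potassium dienolate 5 (not isolated)
Conditions: KN(SiMe3)2, THF, −78 °C; then (±)-trans-3-phenyl-2-(phenylsulfonyl)oxaziridine, −78 °C; aq NH4Cl
Reagents that add atoms: 3-phenyl-2-(phenylsulfonyl)oxaziridine O=S(=O)(c1ccccc1)N1OC1c1ccccc1
Why: Kinetic α'-deprotonation gives the cross-conjugated dienolate, which the N-sulfonyloxaziridine hydroxylates at C6 (Davis oxidation); the new carbinol centre is racemic at this stage.

Step 4
Reactants: 6 rac-6-hydroxy-3-methyl-2-(prop-2-en-1-yl)cyclohex-2-en-1-one; 7 ethenyl acetate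
Product: 8 (1R)-4-methyl-2-oxo-3-(prop-2-en-1-yl)cyclohex-3-en-1-yl acetate
Conditions: lipase B from Candida antarctica (immobilised; serine hydrolase of the lipase class), 7 (3 equiv), t-BuOMe, 30 °C, stopped near half conversion
Reagents that add atoms: none
Why: Lipase-catalysed irreversible acyl transfer (kinetic resolution) should acylate the (R)-alcohol, whose large enone side and small CH2 side fit the enzyme pockets, leaving the (S)-alcohol to be separated; this fixes the absolute configuration of the route.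

Step 5
Reactants: 8 (1R)-4-methyl-2-oxo-3-(prop-2-en-1-yl)cyclohex-3-en-1-yl acetate
Product: 10 (1R,2S)-2,4-dimethyl-3-(prop-2-en-1-yl)cyclohex-3-ene-1,2-diol, via bromomagnesium alkoxide 9 (not isolated)
Conditions: MeMgBr (4 equiv), THF, −78 → 0 °C; aq NH4Cl
Reagents that add atoms: methylmagnesium bromide C[Mg]Br
Why: Excess Grignard reagent cleaves the acetate and then adds 1,2 to the β,β-disubstituted enone under chelation control by the magnesium alkoxide, so the methyl group enters trans to the existing oxygen and the cis-diol with the (2S) tertiary carbinol should result.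

Step 6
Reactants: 10 (1R,2S)-2,4-dimethyl-3-(prop-2-en-1-yl)cyclohex-3-ene-1,2-diol
Product: 11 (2S)-2-hydroxy-2,4-dimethyl-3-(prop-2-en-1-yl)cyclohex-3-en-1-one
Conditions: 2-iodoxybenzoic acid (IBX), DMSO, rt
Reagents that add atoms: none
Why: IBX oxidises the secondary alcohol of a 1,2-diol to the α-ketol without C–C cleavage; the tertiary allylic alcohol and its stereocentre (the future C4) are untouched.

Step 7
Reactants: 12 methyl 2-(bromomethyl)prop-2-enoate; 13 bis(pinacolato)diboron
Product: 14 methyl 2-[(4,4,5,5-tetramethyl-1,3,2-dioxaborolan-2-yl)methyl]prop-2-enoate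
Conditions: CuCl (10 mol%), KOAc, DMF, rt
Reagents that add atoms: none
Why: Copper-catalysed borylation of an allylic bromide with B2pin2; direct and allylically transposed substitution give the same product on this allyl unit.

Step 8
Reactants: 11 (2S)-2-hydroxy-2,4-dimethyl-3-(prop-2-en-1-yl)cyclohex-3-en-1-one; 14 methyl 2-[(4,4,5,5-tetramethyl-1,3,2-dioxaborolan-2-yl)methyl]prop-2-enoate
Product: 15 methyl (2E)-4-[(6S)-6-hydroxy-2,6-dimethyl-5-oxocyclohex-1-en-1-yl]-2-[(4,4,5,5-tetramethyl-1,3,2-dioxaborolan-2-yl)methyl]but-2-enoate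
Conditions: second-generation Hoveyda–Grubbs catalyst RuCl2(H2IMes)(=CH-C6H4-2-OiPr) (5 mol%), 14 (3 equiv), CH2Cl2, 40 °C
Reagents that add atoms: none
Why: Olefin cross-metathesis of the terminal alkene with a 1,1-disubstituted acrylate partner (methacrylate type) should give the trisubstituted alkene with the chain trans to the ester (E), i.e. C6 cis to the CH2B group; the tetrasubstituted ring alkene is inert.

Step 9
Reactants: 15 methyl (2E)-4-[(6S)-6-hydroxy-2,6-dimethyl-5-oxocyclohex-1-en-1-yl]-2-[(4,4,5,5-tetramethyl-1,3,2-dioxaborolan-2-yl)methyl]but-2-enoate; 7 ethenyl acetate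
Product: 19 (7R,8R,10R)-3-oxoeudesma-4,11(13)-dien-12,8-olide, via tertiary allyl vinyl ether 16 (not isolated), via rearranged aldehyde 17 (not isolated), via cyclised borate ester 18 (not isolated)
Conditions: 7 (5 equiv), [IrCl(C8H12)]2 (2 mol%; C8H12 = cycloocta-1,5-diene), Na2CO3 (1 equiv), toluene, 105 °C, sealed tube; then p-TsOH·H2O (10 mol%), 60 °C
Reagents that add atoms: none
Why: Proposed new method: the iridium alkoxide of 15 adds to vinyl acetate and loses acetate to give the tertiary allyl vinyl ether 16, which undergoes a [3,3]-sigmatropic (Claisen) shift across C4–C5=C10 to aldehyde 17; the pendant allylboronate then adds to this aldehyde through a six-membered chair transition state and the borate 18 closes onto the ester. The closest known reactions are the iridium-catalysed vinyl transfer from vinyl acetate to allylic alcohols followed by Claisen rearrangement in the same flask, and domino sequences in which an aldehyde generated in situ is trapped by an intramolecular allylboration; their combination and the use on a tertiary α-ketol are new. Ring B closes 6-exo-trig at the aldehyde carbon as a chair in which the C4=C5 bond, exocyclic to the new ring, forces C1 equatorial and the C10 methyl axial, and the lactone ring closes 5-exo-trig at the ester carbon. C10 is set by the C4 carbinol centre, because C9 must bond to the α-face from which the C4–O bond departs (the methyl stays β); C7 and C8 are set by the (E) alkene geometry, which places C6 axial in the boron-containing chair and so gives the C7 side chain equatorial (β) and the C8 oxygen axial (β), cis to each other. The selectivity needed is rearrangement and intramolecular trapping ahead of acetyl transfer, retro-ene loss of acetaldehyde and intermolecular allylboration; the tertiary ketone-flanked allyl ether (the product is a conjugated enone), the inertness of 2-alkoxycarbonyl allylboronates towards ketones and the six-membered ring size of the trap should secure it.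

Step 10
Reactants: 19 (7R,8R,10R)-3-oxoeudesma-4,11(13)-dien-12,8-olide
Product: 22 methyl (7R,8R,10R)-8-acetoxy-3-oxoeudesma-4,11(13)-dien-12-oate, via lithium carboxylate 20 (not isolated), via hydroxy ester 21 (not isolated)
Conditions: LiOH·H2O (1.1 equiv), THF–H2O, 0 °C; evaporation; MeI, DMF, rt; then Ac2O, pyridine, DMAP (cat.), 0 °C → rt
Reagents that add atoms: lithium hydroxide [Li+].[OH-]; iodomethane CI; acetic anhydride CC(=O)OC(C)=O
Why: Saponification of the γ-lactone, O-alkylation of the carboxylate and immediate acetylation of the axial C8 alcohol are telescoped so that the γ-hydroxy ester is acylated before it can re-lactonise; the lactone is the only ester present and no stereocentre is touched.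

Step 11
Reactants: 22 methyl (7R,8R,10R)-8-acetoxy-3-oxoeudesma-4,11(13)-dien-12-oate
Product: 23 methyl (3S,7R,8R,10R)-8-acetoxy-3-hydroxyeudesma-4,11(13)-dien-12-oate
Conditions: NaBH4, CeCl3·7H2O, MeOH, −40 °C
Reagents that add atoms: none
Why: Luche reduction: 1,2-selective hydride delivery to the enone by axial attack on the α-face, opposite the axial C10 methyl, should give the equatorial 3β-alcohol (3S); acrylate and acetate are not reduced under these conditions.

Step 12
Reactants: 23 methyl (3S,7R,8R,10R)-8-acetoxy-3-hydroxyeudesma-4,11(13)-dien-12-oate; 24 (2Z)-2-methylbut-2-enoic acid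
Product: 25 methyl (3S,7R,8R,10R)-8-acetoxy-3-[(2Z)-2-methylbut-2-enoyloxy]eudesma-4,11(13)-dien-12-oate
Conditions: 24, 2,4,6-trichlorobenzoyl chloride, Et3N, toluene, rt; then 23, 75 °C
Reagents that add atoms: none
Why: Yamaguchi-type mixed-anhydride esterification run without a nucleophilic catalyst transfers the angeloyl group without Z to E isomerisation and with retention at C3.

Step 13
Reactants: 25 methyl (3S,7R,8R,10R)-8-acetoxy-3-[(2Z)-2-methylbut-2-enoyloxy]eudesma-4,11(13)-dien-12-oate
Product: 27 methyl (3S,5S,7R,8R,10R)-8-acetoxy-5-hydroxy-3-[(2Z)-2-methylbut-2-enoyloxy]eudesma-4(15),11(13)-dien-12-oate, via 5α-hydroperoxide 26 (not isolated)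
Conditions: O2, visible light, 5,10,15,20-tetraphenylporphyrin (cat.), CH2Cl2, −20 °C; then PPh3, 0 °C
Reagents that add atoms: dioxygen O=O
Why: Schenck ene reaction: singlet oxygen should attack the electron-rich tetrasubstituted C4=C5 bond on the α-face (the β-face carries the axial C10 methyl, the axial C8 acetate and the C3 ester) and can abstract a C15 hydrogen there, whereas the α-hydrogen at C6 is equatorial; this gives the 5α-hydroperoxide with the 4(15)-alkene, which PPh3 reduces to the 5α-alcohol (5S).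

**Compound list**
1 | 2-(prop-2-en-1-yl)cyclohexane-1,3-dione | C=CCC1C(=O)CCCC1=O | starting material
2 | 3-(2-methylpropoxy)-2-(prop-2-en-1-yl)cyclohex-2-en-1-one | C=CCC1=C(OCC(C)C)CCCC1=O | intermediate
3 | lithium 1-methyl-3-(2-methylpropoxy)-2-(prop-2-en-1-yl)cyclohex-2-en-1-olate (racemic) | C=CCC1=C(OCC(C)C)CCCC1(C)[O-].[Li+] | intermediate
4 | 3-methyl-2-(prop-2-en-1-yl)cyclohex-2-en-1-one | C=CCC1=C(C)CCCC1=O | intermediate
5 | potassium 5-methyl-6-(prop-2-en-1-yl)cyclohexa-1,5-dien-1-olate | C=CCC1=C(C)CCC=C1[O-].[K+] | intermediate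
6 | rac-6-hydroxy-3-methyl-2-(prop-2-en-1-yl)cyclohex-2-en-1-one | C=CCC1=C(C)CCC(O)C1=O | intermediate
7 | ethenyl acetate (vinyl acetate) | C=COC(C)=O | starting material
8 | (1R)-4-methyl-2-oxo-3-(prop-2-en-1-yl)cyclohex-3-en-1-yl acetate | O=C1C(CC=C)=C(C)CC[C@H]1OC(C)=O | intermediate
9 | bromomagnesium (1R)-4-methyl-2-oxo-3-(prop-2-en-1-yl)cyclohex-3-en-1-olate | O=C1C(CC=C)=C(C)CC[C@H]1O[Mg]Br | intermediate
10 | (1R,2S)-2,4-dimethyl-3-(prop-2-en-1-yl)cyclohex-3-ene-1,2-diol (cis-diol) | O[C@@H]1CCC(C)=C(CC=C)[C@]1(C)O | intermediate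
11 | (2S)-2-hydroxy-2,4-dimethyl-3-(prop-2-en-1-yl)cyclohex-3-en-1-one | O=C1CCC(C)=C(CC=C)[C@]1(C)O | intermediate
12 | methyl 2-(bromomethyl)prop-2-enoate | C=C(CBr)C(=O)OC | starting material
13 | bis(pinacolato)diboron | CC1(C)OB(OC1(C)C)B1OC(C)(C)C(C)(C)O1 | starting material
14 | methyl 2-[(4,4,5,5-tetramethyl-1,3,2-dioxaborolan-2-yl)methyl]prop-2-enoate | C=C(CB1OC(C)(C)C(C)(C)O1)C(=O)OC | intermediate
15 | methyl (2E)-4-[(6S)-6-hydroxy-2,6-dimethyl-5-oxocyclohex-1-en-1-yl]-2-[(4,4,5,5-tetramethyl-1,3,2-dioxaborolan-2-yl)methyl]but-2-enoate | O=C1CCC(C)=C(C/C=C(\CB2OC(C)(C)C(C)(C)O2)C(=O)OC)[C@]1(C)O | intermediate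
16 | methyl (2E)-4-[(6S)-6-(ethenyloxy)-2,6-dimethyl-5-oxocyclohex-1-en-1-yl]-2-[(4,4,5,5-tetramethyl-1,3,2-dioxaborolan-2-yl)methyl]but-2-enoate | O=C1CCC(C)=C(C/C=C(\CB2OC(C)(C)C(C)(C)O2)C(=O)OC)[C@]1(C)OC=C | intermediate
17 | methyl (2E)-4-[(6R)-2,6-dimethyl-3-oxo-6-(2-oxoethyl)cyclohex-1-en-1-yl]-2-[(4,4,5,5-tetramethyl-1,3,2-dioxaborolan-2-yl)methyl]but-2-enoate | CC1=C(C/C=C(\CB2OC(C)(C)C(C)(C)O2)C(=O)OC)[C@@](C)(CC=O)CCC1=O | intermediate
18 | methyl (7R,8R,10R)-3-oxo-8-[(4,4,5,5-tetramethyl-1,3,2-dioxaborolan-2-yl)oxy]eudesma-4,11(13)-dien-12-oate | C=C(C(=O)OC)[C@H]1CC2=C(C)C(=O)CC[C@]2(C)C[C@H]1OB3OC(C)(C)C(C)(C)O3 | intermediate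
19 | (7R,8R,10R)-3-oxoeudesma-4,11(13)-dien-12,8-olide (8β-oxygen, cis-fused α-methylene lactone) | C=C1C(=O)O[C@@H]2C[C@@]3(C)CCC(=O)C(C)=C3C[C@H]12 | intermediate
20 | lithium (7R,8R,10R)-8-hydroxy-3-oxoeudesma-4,11(13)-dien-12-oate | C=C(C(=O)[O-])[C@H]1CC2=C(C)C(=O)CC[C@]2(C)C[C@H]1O.[Li+] | intermediate
21 | methyl (7R,8R,10R)-8-hydroxy-3-oxoeudesma-4,11(13)-dien-12-oate | C=C(C(=O)OC)[C@H]1CC2=C(C)C(=O)CC[C@]2(C)C[C@H]1O | intermediate
22 | methyl (7R,8R,10R)-8-acetoxy-3-oxoeudesma-4,11(13)-dien-12-oate | C=C(C(=O)OC)[C@H]1CC2=C(C)C(=O)CC[C@]2(C)C[C@H]1OC(C)=O | intermediate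
23 | methyl (3S,7R,8R,10R)-8-acetoxy-3-hydroxyeudesma-4,11(13)-dien-12-oate (3β-OH) | C=C(C(=O)OC)[C@H]1CC2=C(C)[C@@H](O)CC[C@]2(C)C[C@H]1OC(C)=O | intermediate
24 | (2Z)-2-methylbut-2-enoic acid (angelic acid) | C/C=C(/C)C(=O)O | starting material
25 | methyl (3S,7R,8R,10R)-8-acetoxy-3-[(2Z)-2-methylbut-2-enoyloxy]eudesma-4,11(13)-dien-12-oate | C=C(C(=O)OC)[C@H]1CC2=C(C)[C@@H](OC(=O)/C(C)=C\C)CC[C@]2(C)C[C@H]1OC(C)=O | intermediate
26 | methyl (3S,5S,7R,8R,10R)-8-acetoxy-5-hydroperoxy-3-[(2Z)-2-methylbut-2-enoyloxy]eudesma-4(15),11(13)-dien-12-oate | C=C(C(=O)OC)[C@H]1C[C@@]2(OO)C(=C)[C@@H](OC(=O)/C(C)=C\C)CC[C@]2(C)C[C@H]1OC(C)=O | intermediate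
27 | methyl (3S,5S,7R,8R,10R)-8-acetoxy-5-hydroxy-3-[(2Z)-2-methylbut-2-enoyloxy]eudesma-4(15),11(13)-dien-12-oate (CNP0179024.1) | C=C(C(=O)OC)[C@H]1C[C@@]2(O)C(=C)[C@@H](OC(=O)/C(C)=C\C)CC[C@]2(C)C[C@H]1OC(C)=O | target

Total steps: 13. Longest linear sequence: 12 steps (from 1 to 27 through steps 1–6 and 8–13; step 7 is a one-step side branch).

**Steps most likely to fail**

Step 9 (Proposed new method). The iridium catalyst, or acetaldehyde released by competing acetyl transfer, may consume the allylboronate, and O-vinylation of the hindered tertiary ketol may stall. The fallback makes the two bonds one after the other by known reactions. It sets out from 11: vinyl exchange with ethyl vinyl ether under Hg(OAc)2 catalysis (divalent mercury) should give the vinyl ether (2S)-2-(ethenyloxy)-2,4-dimethyl-3-(prop-2-en-1-yl)cyclohex-3-en-1-one F1. Thermal Claisen rearrangement (toluene, 110 °C) should then give 2-[(1R)-1,3-dimethyl-4-oxo-2-(prop-2-en-1-yl)cyclohex-2-en-1-yl]acetaldehyde F2. Cross-metathesis of F2 with 14 gives 17, which closes by allylboration (thermally or with Sc(OTf)3) to 18 and with p-TsOH to 19, where the route is rejoined.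

Step 10. Conjugate addition of hydroxide or of the acylation catalyst to the exocyclic methylene, and re-closure of the lactone during the slow acetylation of the hindered axial alcohol, may erode the material. The fallback masks the methylene; it sets out from 19. Dimethylamine adds to give (7R,8R,10R)-13-(dimethylamino)-3-oxoeudesm-4-en-12,8-olide F3 (C11 epimers). LiOH opens it to lithium (7R,8R,10R)-13-(dimethylamino)-8-hydroxy-3-oxoeudesm-4-en-12-oate F4. Excess MeI esterifies and quaternises it to methyl (7R,8R,10R)-8-hydroxy-3-oxo-13-(trimethylammonio)eudesm-4-en-12-oate iodide F5. Ac2O/DMAP, now usable in large excess because no Michael acceptor is present, gives methyl (7R,8R,10R)-8-acetoxy-3-oxo-13-(trimethylammonio)eudesm-4-en-12-oate iodide F6. Aqueous NaHCO3 then eliminates trimethylamine and returns the route to 22.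

Step 13. Hydrogen abstraction from C3 or C6 instead of C15, attack of singlet oxygen on the β-face, or further reaction of the allylic hydroperoxide may lower the selectivity. The fallback replaces the ene reaction by epoxidation and base-mediated epoxide opening; it sets out from 25. m-CPBA (NaHCO3, CH2Cl2) should epoxidise the C4=C5 bond on the α-face to methyl (3S,7R,8R,10R)-8-acetoxy-4α,5α-epoxy-3-[(2Z)-2-methylbut-2-enoyloxy]eudesm-11(13)-en-12-oate F7. Diethylaluminium 2,2,6,6-tetramethylpiperidide (Et2AlNC9H18, toluene, 0 °C) should then remove a C15 proton and open the epoxide to the 5α-hydroxy-4(15)-ene, which is 27.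

**Further compounds**
F1 | step 9 | (2S)-2-(ethenyloxy)-2,4-dimethyl-3-(prop-2-en-1-yl)cyclohex-3-en-1-one | O=C1CCC(C)=C(CC=C)[C@]1(C)OC=C
F2 | step 9 | 2-[(1R)-1,3-dimethyl-4-oxo-2-(prop-2-en-1-yl)cyclohex-2-en-1-yl]acetaldehyde | CC1=C(CC=C)[C@@](C)(CC=O)CCC1=O
F3 | step 10 | (7R,8R,10R)-13-(dimethylamino)-3-oxoeudesm-4-en-12,8-olide (C11 epimers) | CN(C)CC1C(=O)O[C@@H]2C[C@@]3(C)CCC(=O)C(C)=C3C[C@H]12
F4 | step 10 | lithium (7R,8R,10R)-13-(dimethylamino)-8-hydroxy-3-oxoeudesm-4-en-12-oate | CN(C)CC(C(=O)[O-])[C@H]1CC2=C(C)C(=O)CC[C@]2(C)C[C@H]1O.[Li+]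
F5 | step 10 | methyl (7R,8R,10R)-8-hydroxy-3-oxo-13-(trimethylammonio)eudesm-4-en-12-oate iodide | C[N+](C)(C)CC(C(=O)OC)[C@H]1CC2=C(C)C(=O)CC[C@]2(C)C[C@H]1O.[I-]
F6 | step 10 | methyl (7R,8R,10R)-8-acetoxy-3-oxo-13-(trimethylammonio)eudesm-4-en-12-oate iodide | C[N+](C)(C)CC(C(=O)OC)[C@H]1CC2=C(C)C(=O)CC[C@]2(C)C[C@H]1OC(C)=O.[I-]
F7 | step 13 | methyl (3S,7R,8R,10R)-8-acetoxy-4α,5α-epoxy-3-[(2Z)-2-methylbut-2-enoyloxy]eudesm-11(13)-en-12-oate | C=C(C(=O)OC)[C@H]1C[C@@]23O[C@]2(C)[C@@H](OC(=O)/C(C)=C\C)CC[C@]3(C)C[C@H]1OC(C)=O
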